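The rate constants were chosen freely; the result is computed.

The starting material was what I followed, through two tanks and a closed flask, to see how much of it became target.

    starting material ⇌ intermediate A (K1 = 0.28, k1 = 0.094 s⁻¹)
    starting material → intermediate B (k2 = 0.019 s⁻¹)
    intermediate B → target (k3 = 0.075 s⁻¹)
    target ⇌ isomer of the product (K4 = 0.79, k4 = 0.012 s⁻¹)
    starting material ⇌ dormant form (K5 = 5.0, k5 = 0.011 s⁻¹)

the same everywhere: starting material 0.050 M

|  | remark | time |
|---|---|---|
| spring | a single well-mixed tank run continuously and read at steady state, 30 s in it on average |  |
| winter | a closed flask charged with all of it at once and left for 30 s | 30 s |
| summer | a single well-mixed tank run continuously and read at steady state, 150 s in it on average |  |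

- the set-up with the highest amount of target at the outlet or at the end, in percent of the starting material put in ("none" if the first two lie within 2 percentage points) (spring / winter / summer / none)
- amount of target at the outlet or at the end, in percent of the starting material put in, spring
- amount of target at the outlet or at the end, in percent of the starting material put in, winter
- amount of target at the outlet or at the end, in percent of the starting material put in, summer

**Fastest rung.** I lumped starting material and intermediate A into one pool, a rapid pre-equilibrium with [intermediate A]/[starting material] near 0.28. The pool leaks at 0.0234 s⁻¹, a half-life of 29.6 s, and the forward half-life of the first step, 7.4 s, is shorter.

**Next rung.** Intermediate B has a half-life of 9.24 s, also shorter than the leak, so I expected it to stay a small stock on the way to target.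

**The split.** The pool leaks towards intermediate B and towards the dormant form. Dividing these two rates cancels both [starting material] and time, leaving the split, a selectivity factor: 1.73 parts enter the main line (intermediate B, target and isomer of the product together) for each part that turns dormant. The dormant form returns with a half-life of 315 s, longer than either holding time. In the closed flask of winter I therefore kept the split fixed. In a tank the dormant form leaves by the outlet as well as by return, so at steady state the ratio of main line to dormant form is the split times one plus the return rate times the mean residence time. That factor is 1.07 for spring and 1.33 for summer, which raises the split in summer to 2.30.

**Slowest rung.** In winter the main line takes 63.3% of each leak, which put 32.0% in it. For the tanks I balanced the charge over the pool, the dormant form and the main line, which put 26.4% in the main line for spring and 53.1% for summer. The passage to the isomer, with a half-life of 58 s, costs the summer tank most. After taking off intermediate B and the isomer, I reckoned 14.6% of target for spring and 31.5% for summer. For winter I reckoned 20.8% before any isomer is taken off. Summer came out ahead.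

The forecast gave 14.8%, 19.3% and 31.5%, with summer first, remarking of that tank that “its long residence time more than outweighs the losses to the isomer and dormant form”.

**Result.** The simulation gave 14.8% for spring, 18.6% for winter and 31.5% for summer, so summer led. Winter at 30.0 s still held 38.3% as starting material. Its dormant form, 18.0%, times the split gives 31.1%, and its main line held 32.3%. The same flask read at 8.00 s held 6.61% dormant, which gives 11.4%, and its main line held 11.5%.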